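**Plan**

1. Retrosynthesis: the C12 acid and the 6-OH are released last from a C6–O–C12 ether ring and the ester is cut at O8. Ring bonds C7–C8 and C5–C10 are then cut together, opening the carbocycle to acyclic dienol 14. Dienol 14 is cut at O6–C12, C4–C15, C5–C6 (acetylide plus Weinreb amide) and C3–C8 (propargylation).
2. Enabling feature: C10 and C5 each carry a vinyl-type group (C1=C2 and C4=C3). These are the two π bonds left by a [3,3] shift of C10=C9–C8(O⁻)–C3–C4=C5, and the same shift frees C8 as an aldehyde. C7 with its C11=C13 methylene is what a carbonyl-ene reaction of a C7=C11–CH3 alkene leaves.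
3. Helper: a temporary 2,5-dihydrofuran ring (O–C6–C7=C11–C12) carries that ene alkene. It forces C6–O and C7–C11 cis, supplies the transferred hydrogen and holds C12 as a masked carboxyl; it is opened in steps 18 and 20.
4. Forward: the chain is assembled (steps 1–11), one cascade closes the cyclohexane (step 12), C8 is inverted by oxidation and reduction, acylated, and C12 is oxidised.
5. Stereochemistry: C8 (catalytic propargylation) is relayed to C10 and C5 through a chair; C6 comes from asymmetric transfer hydrogenation; C7 from the cis ring fusion; the final C8 from hydride attack on the α face. Both Z olefins of 14 come from the Z enynol and from trans-hydroalumination.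

Key step: step 12

Remark: atoms are numbered as in elemane (ring C5–C10; C10 bears CH3-14 and vinyl C1=C2; C5 bears C4(=C3)–C15; C7 bears C11(=C13)–C12) and β is the ring face of CH3-14; (S)-TRIP and the (R,R) ruthenium catalyst are assumed to give the senses drawn, the antipodes being used otherwise.

**Route**

Step 1
Reactants: 1 (2Z)-3-methylpent-2-en-4-yn-1-ol
Product: 2 (2Z)-3-methylpenta-2,4-dien-1-ol
Conditions: H2 (1 atm), Pd/CaCO3 poisoned with Pb(OAc)2, quinoline, EtOAc, 0 °C
Reagents that add atoms: none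
Why: Lindlar-type semi-hydrogenation should stop at the alkene, turning the terminal alkyne into the vinyl group and leaving the 2Z olefin untouched.

Step 2
Reactants: 2 (2Z)-3-methylpenta-2,4-dien-1-ol
Product: 3 (2Z)-3-methylpenta-2,4-dienal
Conditions: MnO2, CH2Cl2, rt, used at once
Reagents that add atoms: none
Why: Allylic oxidation with MnO2 is neutral and should preserve the 2Z geometry of the dienal.

Step 3
Reactants: 3 (2Z)-3-methylpenta-2,4-dienal
Product: 4 (4S,5Z)-6-methylocta-5,7-dien-1-yn-4-ol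
Conditions: allenylboronic acid pinacol ester, (S)-TRIP phosphoric acid (5 mol %), 4 Å MS, toluene, 0 °C
Reagents that add atoms: 4,4,5,5-tetramethyl-2-(propa-1,2-dien-1-yl)-1,3,2-dioxaborolane, C=C=CB1OC(C)(C)C(C)(C)O1
Why: Chiral phosphoric acid-catalysed propargylboration proceeds through a six-membered SE2′ transition state in which the catalyst selects the aldehyde face, which should set C8 as S.

Step 4
Reactants: 5 4-methylfuran-2(5H)-one
Product: 6 (2Z)-4-hydroxy-N-methoxy-N,3-dimethylbut-2-enamide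
Conditions: MeNH(OMe)·HCl, Me3Al, CH2Cl2, 0 °C to rt
Reagents that add atoms: N,O-dimethylhydroxylamine hydrochloride, CNOC.Cl
Why: Weinreb aminolysis of the lactone with the aluminium amide opens the ring, and the Z olefin (C12 cis to C6) is the one fixed by the ring.

Step 5
Reactants: 6 (2Z)-4-hydroxy-N-methoxy-N,3-dimethylbut-2-enamide
Product: 7 (2Z)-4-[methoxy(methyl)amino]-2-methyl-4-oxobut-2-en-1-yl 2,2-dimethylpropanoate
Conditions: t-BuCOCl, pyridine, DMAP (cat.), CH2Cl2, 0 °C
Reagents that add atoms: 2,2-dimethylpropanoyl chloride, CC(C)(C)C(=O)Cl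
Why: O-acylation blocks relactonisation, and the hindered pivalate should resist the acetylide of step 6 at low temperature and then fall to the hydride of step 8.

Step 6
Reactants: 4 (4S,5Z)-6-methylocta-5,7-dien-1-yn-4-ol; 7 (2Z)-4-[methoxy(methyl)amino]-2-methyl-4-oxobut-2-en-1-yl 2,2-dimethylpropanoate
Product: 8 (2Z,8S,9Z)-8-hydroxy-2,10-dimethyl-4-oxododeca-2,9,11-trien-5-yn-1-yl 2,2-dimethylpropanoate
Conditions: n-BuLi (2.05 equiv), THF, −78 °C; then 7, −78 to −20 °C; aq NH4Cl
Reagents that add atoms: none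
Why: In this Weinreb ketone synthesis the dilithiated alkynol (alkoxide and acetylide) is acylated at carbon, and the chelated tetrahedral adduct stops the addition at the ynone.

Step 7
Reactants: 8 (2Z,8S,9Z)-8-hydroxy-2,10-dimethyl-4-oxododeca-2,9,11-trien-5-yn-1-yl 2,2-dimethylpropanoate
Product: 9 (2Z,4R,8S,9Z)-4,8-dihydroxy-2,10-dimethyldodeca-2,9,11-trien-5-yn-1-yl 2,2-dimethylpropanoate
Conditions: RuCl(p-cymene)[(R,R)-TsDPEN] (2 mol %), HCO2H–Et3N (5:2), CH2Cl2, rt
Reagents that add atoms: none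
Why: In this Noyori asymmetric transfer hydrogenation the alkynyl group should direct hydride delivery so that C6 is set as R, and formic acid as an irreversible donor avoids redox scrambling of the C8 carbinol.

Step 8
Reactants: 9 (2Z,4R,8S,9Z)-4,8-dihydroxy-2,10-dimethyldodeca-2,9,11-trien-5-yn-1-yl 2,2-dimethylpropanoate
Product: 11 (2Z,4R,5Z,8S,9Z)-6-iodo-2,10-dimethyldodeca-2,5,9,11-tetraene-1,4,8-triol, via sodium alkenylalanate 10 (not isolated)
Conditions: NaAlH2(OCH2CH2OMe)2 (4 equiv), THF, 0 °C to rt; EtOAc; I2, −78 °C; aq KNaC4H4O6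
Reagents that add atoms: iodine, II
Why: Hydroxyl-directed trans-hydroalumination places aluminium on the distal alkyne carbon (C4) cis to the C6 carbinol, iodination of the C–Al bond occurs with retention to give the Z vinyl iodide, and the excess hydride cleaves the pivalate.

Step 9
Reactants: 11 (2Z,4R,5Z,8S,9Z)-6-iodo-2,10-dimethyldodeca-2,5,9,11-tetraene-1,4,8-triol
Product: 12 (3Z,5S,7Z)-7-iodo-3-methyl-8-[(2R)-4-methyl-2,5-dihydrofuran-2-yl]octa-1,3,7-trien-5-ol
Conditions: PPh3, DIAD, THF, 0 °C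
Reagents that add atoms: none
Why: In this Mitsunobu cyclodehydration the primary allylic C12 hydroxyl is activated and displaced by the C6 hydroxyl in a 5-exo-tet closure, so the C6 configuration is retained.

Step 10
Reactants: 12 (3Z,5S,7Z)-7-iodo-3-methyl-8-[(2R)-4-methyl-2,5-dihydrofuran-2-yl]octa-1,3,7-trien-5-ol
Product: 13 (3Z,5S,7Z)-7-(hydroxymethyl)-3-methyl-8-[(2R)-4-methyl-2,5-dihydrofuran-2-yl]octa-1,3,7-trien-5-ol
Conditions: Bu3SnCH2OH, Pd(PPh3)4 (5 mol %), 1,4-dioxane, 90 °C
Reagents that add atoms: (tributylstannyl)methanol, CCCC[Sn](CO)(CCCC)CCCC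
Why: Stille coupling transfers the hydroxymethyl group (C15) to the vinyl iodide with retention, so C15 ends cis to C6.

Step 11
Reactants: 13 (3Z,5S,7Z)-7-(hydroxymethyl)-3-methyl-8-[(2R)-4-methyl-2,5-dihydrofuran-2-yl]octa-1,3,7-trien-5-ol
Product: 14 (3Z,5S,7Z)-3-methyl-8-[(2R)-4-methyl-2,5-dihydrofuran-2-yl]-7-{[tri(propan-2-yl)silyl]oxymethyl}octa-1,3,7-trien-5-ol
Conditions: i-Pr3SiCl, imidazole, DMF, 0 °C
Reagents that add atoms: chlorotri(propan-2-yl)silane, CC(C)[Si](Cl)(C(C)C)C(C)C
Why: Selective silylation: the bulky silyl chloride should react only at the primary hydroxyl, leaving the C8 carbinol free for the rearrangement.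

Step 12
Reactants: 14 (3Z,5S,7Z)-3-methyl-8-[(2R)-4-methyl-2,5-dihydrofuran-2-yl]-7-{[tri(propan-2-yl)silyl]oxymethyl}octa-1,3,7-trien-5-ol
Product: 17 6β,12-epoxy-15-{[tri(propan-2-yl)silyl]oxy}elema-1,3,11(13)-trien-8α-ol, via potassium enolate 15 (not isolated), via aldehyde 16 (not isolated)
Conditions: KN(SiMe3)2 (1.1 equiv), 18-crown-6, THF, −78 to 0 °C; AcOH (1.1 equiv), −78 °C; solvent switched to CH2Cl2 in the same flask; Me2AlCl (3 equiv), −78 to −20 °C
Reagents that add atoms: none
Why: The potassium alkoxide of 14 undergoes a charge-accelerated [3,3] shift (anionic oxy-Cope rearrangement) through a chair in which C10–C5 forms and C8–C3 breaks, giving enolate 15 and, on protonation, aldehyde 16; Me2AlCl then promotes an intramolecular carbonyl-ene reaction in which C8 adds to C7 of the dihydrofuran alkene while a hydrogen of the C11 methyl passes to oxygen, leaving the C11=C13 methylene. The closest known reaction types are tandem oxy-Cope/ene sequences and the citronellal-to-isopulegol cyclisation. The cyclohexane ring closes in 6-exo-trig fashion (the aldehyde carbon attacks an alkene whose second carbon stays outside the new ring) and ends cis-fused to the five-membered ether ring. C10 and C5 are set by the chair: the 3Z olefin puts the vinyl group axial and the methyl equatorial, the 7Z olefin puts C6 equatorial, and the C8–O⁻ bond stays equatorial because an axial oxygen would clash with the axial vinyl, so the S carbinol is relayed to 10S,5R; the C6 centre reinforces this, since with H6 eclipsing C4–C15 the new bond forms anti to C6–C7. C7 is fixed by the three-atom tether, which can reach only the dihydrofuran face that carries C5 and so places O6 and C11 cis, while C8 is expected as the equatorial 8α-alcohol and is corrected in steps 13 and 14. The step needs the concerted [3,3] path over fragmentation or a 1,3-shift (favoured by the crown-ether-separated alkoxide at low temperature) and hydrogen transfer from the methyl, not the ring CH2 (the equatorial carbonyl oxygen reaches the substituent syn to H7).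

Step 13
Reactants: 17 6β,12-epoxy-15-{[tri(propan-2-yl)silyl]oxy}elema-1,3,11(13)-trien-8α-ol
Product: 18 6β,12-epoxy-15-{[tri(propan-2-yl)silyl]oxy}elema-1,3,11(13)-trien-8-one
Conditions: Dess–Martin periodinane, NaHCO3, CH2Cl2, 0 °C
Reagents that add atoms: none
Why: Buffered Dess–Martin oxidation is non-enolising and should give the β,γ-unsaturated ketone without moving the exocyclic double bond or epimerising C7.

Step 14
Reactants: 18 6β,12-epoxy-15-{[tri(propan-2-yl)silyl]oxy}elema-1,3,11(13)-trien-8-one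
Product: 19 6β,12-epoxy-15-{[tri(propan-2-yl)silyl]oxy}elema-1,3,11(13)-trien-8β-ol
Conditions: LiBH(s-Bu)3, THF, −78 °C
Reagents that add atoms: none
Why: In this substrate-controlled ketone reduction the bulky hydride should attack from the α face, away from the axial C10 methyl and the β-oriented C6–O bond of the ring fusion, to give the axial 8β-alcohol.

Step 15
Reactants: 20 3-methylfuran-2(5H)-one
Product: 21 (2Z)-4-chloro-2-methylbut-2-enoyl chloride
Conditions: SOCl2, ZnCl2 (cat.), 60 °C
Reagents that add atoms: thionyl chloride, O=S(Cl)Cl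
Why: Lewis-acid-catalysed lactone opening by thionyl chloride (chloride at the allylic O–CH2, carboxyl to acid chloride) keeps the Z geometry that the ring imposes.

Step 16
Reactants: 19 6β,12-epoxy-15-{[tri(propan-2-yl)silyl]oxy}elema-1,3,11(13)-trien-8β-ol; 21 (2Z)-4-chloro-2-methylbut-2-enoyl chloride
Product: 22 6β,12-epoxy-15-{[tri(propan-2-yl)silyl]oxy}elema-1,3,11(13)-trien-8β-yl (2Z)-4-chloro-2-methylbut-2-enoate
Conditions: LiN(SiMe3)2, THF, −78 °C; then 21, −78 to 0 °C
Reagents that add atoms: none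
Why: O-acylation of the lithium alkoxide of the hindered axial alcohol by the acid chloride is faster than displacement of the allylic chloride, and the cold, amine-free conditions should avoid Z-to-E isomerisation.

Step 17
Reactants: 22 6β,12-epoxy-15-{[tri(propan-2-yl)silyl]oxy}elema-1,3,11(13)-trien-8β-yl (2Z)-4-chloro-2-methylbut-2-enoate
Product: 23 6β,12-epoxy-15-{[tri(propan-2-yl)silyl]oxy}elema-1,3,11(13)-trien-8β-yl (2Z)-4-acetoxy-2-methylbut-2-enoate
Conditions: CsOAc, 18-crown-6, MeCN, 40 °C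
Reagents that add atoms: caesium acetate, CC(=O)[O-].[Cs+]
Why: SN2 displacement of the primary allylic chloride by acetate installs the 4-acetoxy group and leaves the Z enoate unchanged.

Step 18
Reactants: 23 6β,12-epoxy-15-{[tri(propan-2-yl)silyl]oxy}elema-1,3,11(13)-trien-8β-yl (2Z)-4-acetoxy-2-methylbut-2-enoate
Product: 24 6β,12-epoxy-12-hydroxy-15-{[tri(propan-2-yl)silyl]oxy}elema-1,3,11(13)-trien-8β-yl (2Z)-4-acetoxy-2-methylbut-2-enoate (lactol, both C12 epimers)
Conditions: SeO2, pyridine, wet 1,4-dioxane, 60 °C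
Reagents that add atoms: selenium dioxide, O=[Se]=O
Why: In this Riley allylic oxidation SeO2 should add in an ene step to the strained exocyclic C11=C13 alkene with loss of a ring C12–H (a CH2 next to the ether oxygen, preferred over the C7 methine), and the [2,3] shift returns oxygen to C12; the C4=C3 alkene should react more slowly because its allylic CH2 is shielded by the bulky silyl ether.

Step 19
Reactants: 24 6β,12-epoxy-12-hydroxy-15-{[tri(propan-2-yl)silyl]oxy}elema-1,3,11(13)-trien-8β-yl (2Z)-4-acetoxy-2-methylbut-2-enoate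
Product: 25 6β,12-epoxy-12,15-dihydroxyelema-1,3,11(13)-trien-8β-yl (2Z)-4-acetoxy-2-methylbut-2-enoate
Conditions: HF·pyridine, pyridine, THF, 0 °C to rt
Reagents that add atoms: none
Why: Buffered fluoride desilylation should free the 15-OH without acyl migration, and it is placed before the acid is formed so that the γ-hydroxy acid never meets HF.

Step 20
Reactants: 25 6β,12-epoxy-12,15-dihydroxyelema-1,3,11(13)-trien-8β-yl (2Z)-4-acetoxy-2-methylbut-2-enoate
Product: 26 8β-{[(2Z)-4-acetoxy-2-methylbut-2-enoyl]oxy}-6β,15-dihydroxyelema-1,3,11(13)-trien-12-oic acid (5R,6S,7S,8R,10S; the target)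
Conditions: NaClO2, NaH2PO4, 2-methyl-2-butene, t-BuOH–H2O, 0 °C
Reagents that add atoms: sodium chlorite, [Na+].[O-]Cl=O
Why: Pinnick oxidation should act on the open hydroxy-aldehyde form of the lactol, giving the acrylic acid and releasing the 6β-hydroxyl, while the alkene scavenger and the mild buffer protect the olefins and limit relactonisation.

**Compound list**

1 | (2Z)-3-methylpent-2-en-4-yn-1-ol | C#C/C(C)=C\CO | starting material
2 | (2Z)-3-methylpenta-2,4-dien-1-ol | C=C/C(C)=C\CO | intermediate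
3 | (2Z)-3-methylpenta-2,4-dienal | C=C/C(C)=C\C=O | intermediate
4 | (4S,5Z)-6-methylocta-5,7-dien-1-yn-4-ol | C#CC[C@H](O)/C=C(C)\C=C | intermediate
5 | 4-methylfuran-2(5H)-one | CC1=CC(=O)OC1 | starting material
6 | (2Z)-4-hydroxy-N-methoxy-N,3-dimethylbut-2-enamide | CON(C)C(=O)/C=C(C)\CO | intermediate
7 | (2Z)-4-[methoxy(methyl)amino]-2-methyl-4-oxobut-2-en-1-yl 2,2-dimethylpropanoate | CON(C)C(=O)/C=C(C)\COC(=O)C(C)(C)C | intermediate
8 | (2Z,8S,9Z)-8-hydroxy-2,10-dimethyl-4-oxododeca-2,9,11-trien-5-yn-1-yl 2,2-dimethylpropanoate | C=C/C(C)=C\[C@@H](O)CC#CC(=O)/C=C(C)\COC(=O)C(C)(C)C | intermediate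
9 | (2Z,4R,8S,9Z)-4,8-dihydroxy-2,10-dimethyldodeca-2,9,11-trien-5-yn-1-yl 2,2-dimethylpropanoate | C=C/C(C)=C\[C@@H](O)CC#C[C@H](O)/C=C(C)\COC(=O)C(C)(C)C | intermediate
10 | sodium alkenylalanate from trans-hydroalumination of 9: five-membered O–Al–C4=C5–C6 ring, drawn in simplified form with the other hydroxyls free and two 2-methoxyethoxide ligands on aluminium | [Na+].C=C/C(C)=C\[C@@H](O)CC1=C[C@@H](/C=C(C)\CO)O[Al-]1(OCCOC)OCCOC | intermediate
11 | (2Z,4R,5Z,8S,9Z)-6-iodo-2,10-dimethyldodeca-2,5,9,11-tetraene-1,4,8-triol | C=C/C(C)=C\[C@@H](O)C/C(I)=C/[C@H](O)/C=C(C)\CO | intermediate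
12 | (3Z,5S,7Z)-7-iodo-3-methyl-8-[(2R)-4-methyl-2,5-dihydrofuran-2-yl]octa-1,3,7-trien-5-ol | C=C/C(C)=C\[C@@H](O)C/C(I)=C/[C@H]1C=C(C)CO1 | intermediate
13 | (3Z,5S,7Z)-7-(hydroxymethyl)-3-methyl-8-[(2R)-4-methyl-2,5-dihydrofuran-2-yl]octa-1,3,7-trien-5-ol | C=C/C(C)=C\[C@@H](O)C/C(CO)=C/[C@H]1C=C(C)CO1 | intermediate
14 | (3Z,5S,7Z)-3-methyl-8-[(2R)-4-methyl-2,5-dihydrofuran-2-yl]-7-{[tri(propan-2-yl)silyl]oxymethyl}octa-1,3,7-trien-5-ol | C=C/C(C)=C\[C@@H](O)C/C(CO[Si](C(C)C)(C(C)C)C(C)C)=C/[C@H]1C=C(C)CO1 | intermediate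
15 | potassium (E)-enolate of aldehyde 16 | [K+].[O-]/C=C/[C@@](C)(C=C)[C@H](C(=C)CO[Si](C(C)C)(C(C)C)C(C)C)[C@H]1C=C(C)CO1 | intermediate
16 | (3S,4R)-3-ethenyl-3-methyl-4-[(2R)-4-methyl-2,5-dihydrofuran-2-yl]-5-{[tri(propan-2-yl)silyl]oxymethyl}hex-5-enal | O=CC[C@@](C)(C=C)[C@H](C(=C)CO[Si](C(C)C)(C(C)C)C(C)C)[C@H]1C=C(C)CO1 | intermediate
17 | 6β,12-epoxy-15-{[tri(propan-2-yl)silyl]oxy}elema-1,3,11(13)-trien-8α-ol (cyclohexane cis-fused at C6–C7 to a 3-methylenetetrahydrofuran; CH3-14, C4, O6 and C11 all β) | C=C[C@]1(C)C[C@H](O)[C@H]2C(=C)CO[C@H]2[C@H]1C(=C)CO[Si](C(C)C)(C(C)C)C(C)C | intermediate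
18 | 6β,12-epoxy-15-{[tri(propan-2-yl)silyl]oxy}elema-1,3,11(13)-trien-8-one | C=C[C@]1(C)CC(=O)[C@H]2C(=C)CO[C@H]2[C@H]1C(=C)CO[Si](C(C)C)(C(C)C)C(C)C | intermediate
19 | 6β,12-epoxy-15-{[tri(propan-2-yl)silyl]oxy}elema-1,3,11(13)-trien-8β-ol | C=C[C@]1(C)C[C@@H](O)[C@H]2C(=C)CO[C@H]2[C@H]1C(=C)CO[Si](C(C)C)(C(C)C)C(C)C | intermediate
20 | 3-methylfuran-2(5H)-one | CC1=CCOC1=O | starting material
21 | (2Z)-4-chloro-2-methylbut-2-enoyl chloride | O=C(Cl)/C(C)=C\CCl | intermediate
22 | 6β,12-epoxy-15-{[tri(propan-2-yl)silyl]oxy}elema-1,3,11(13)-trien-8β-yl (2Z)-4-chloro-2-methylbut-2-enoate | C=C[C@]1(C)C[C@@H](OC(=O)/C(C)=C\CCl)[C@H]2C(=C)CO[C@H]2[C@H]1C(=C)CO[Si](C(C)C)(C(C)C)C(C)C | intermediate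
23 | 6β,12-epoxy-15-{[tri(propan-2-yl)silyl]oxy}elema-1,3,11(13)-trien-8β-yl (2Z)-4-acetoxy-2-methylbut-2-enoate | C=C[C@]1(C)C[C@@H](OC(=O)/C(C)=C\COC(C)=O)[C@H]2C(=C)CO[C@H]2[C@H]1C(=C)CO[Si](C(C)C)(C(C)C)C(C)C | intermediate
24 | 6β,12-epoxy-12-hydroxy-15-{[tri(propan-2-yl)silyl]oxy}elema-1,3,11(13)-trien-8β-yl (2Z)-4-acetoxy-2-methylbut-2-enoate (lactol, C12 epimers) | C=C[C@]1(C)C[C@@H](OC(=O)/C(C)=C\COC(C)=O)[C@H]2C(=C)C(O)O[C@H]2[C@H]1C(=C)CO[Si](C(C)C)(C(C)C)C(C)C | intermediate
25 | 6β,12-epoxy-12,15-dihydroxyelema-1,3,11(13)-trien-8β-yl (2Z)-4-acetoxy-2-methylbut-2-enoate (lactol, C12 epimers) | C=C[C@]1(C)C[C@@H](OC(=O)/C(C)=C\COC(C)=O)[C@H]2C(=C)C(O)O[C@H]2[C@H]1C(=C)CO | intermediate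
26 | 8β-{[(2Z)-4-acetoxy-2-methylbut-2-enoyl]oxy}-6β,15-dihydroxyelema-1,3,11(13)-trien-12-oic acid (5R,6S,7S,8R,10S) | C=C[C@]1(C)C[C@@H](OC(=O)/C(C)=C\COC(C)=O)[C@@H](C(=C)C(=O)O)[C@@H](O)[C@H]1C(=C)CO | target

**Step count**

Total: 20 steps. Longest linear sequence: 17 steps (steps 1–3, 6–14 and 16–20).

**Steps most likely to fail**

Step 12. The alkoxide may fragment heterolytically or rearrange by a stepwise 1,3-shift instead of the concerted chair, eroding the chirality transfer. In the second half the Lewis acid may ionise the allylic ether, or hydrogen may be transferred from the ring CH2 instead of the methyl group. The fallback sets out from 14 and comes back at 18. The rearrangement is run alone (KN(SiMe3)2, 18-crown-6, THF, then aq NH4Cl) and aldehyde 16 is isolated. Chlorite oxidation (NaClO2, NaH2PO4, 2-methyl-2-butene) gives (3S,4R)-3-ethenyl-3-methyl-4-[(2R)-4-methyl-2,5-dihydrofuran-2-yl]-5-{[tri(propan-2-yl)silyl]oxymethyl}hex-5-enoic acid F1. Trifluoroacetic anhydride in CH2Cl2 converts it into the mixed anhydride, which acylates C7 of the dihydrofuran alkene intramolecularly with loss of a methyl proton (olefin acylation, as in the cyclisation of citronellic acid derivatives to isopulegone). This gives ketone 18 directly, and the route continues with step 14.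

Step 18. Site selectivity may be poor, with the selenium reagent also attacking the second 2-substituted allylic ether (C15–H next to the silyl ether), or the lactol may be over-oxidised to the lactone. The fallback sets out from 23 and comes back at 25. The silyl ether is removed first (HF·pyridine, pyridine, THF) to give 6β,12-epoxy-15-hydroxyelema-1,3,11(13)-trien-8β-yl (2Z)-4-acetoxy-2-methylbut-2-enoate F2. Chloroacetic anhydride and pyridine convert it into the 15-chloroacetate F3, whose electron-poor acyloxy group deactivates the C4=C3 allylic system. SeO2 oxidation is then confined to the ring CH2 and gives the 12-hydroxy lactol 15-chloroacetate F4. Thiourea with NaHCO3 in EtOH removes the chloroacetate in the presence of the acetate and the enoate ester to give 25.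

Step 3. The sensitive 2Z dienal may isomerise to the E isomer under acid catalysis, or the face selectivity may be insufficient. The fallback sets out from 3 and comes back at 4. Barbier propargylation (propargyl bromide, Zn, THF–aq NH4Cl) gives racemic (5Z)-6-methylocta-5,7-dien-1-yn-4-ol F5. Lipase kinetic resolution (Candida antarctica lipase B, vinyl acetate, hexane) should acetylate the R enantiomer to (4R,5Z)-6-methylocta-5,7-dien-1-yn-4-yl acetate F6 and leave (S)-alcohol 4, which is separated and used in step 6.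

**Further compounds**

F1 | step 12 | (3S,4R)-3-ethenyl-3-methyl-4-[(2R)-4-methyl-2,5-dihydrofuran-2-yl]-5-{[tri(propan-2-yl)silyl]oxymethyl}hex-5-enoic acid | OC(=O)C[C@@](C)(C=C)[C@H](C(=C)CO[Si](C(C)C)(C(C)C)C(C)C)[C@H]1C=C(C)CO1
F2 | step 18 | 6β,12-epoxy-15-hydroxyelema-1,3,11(13)-trien-8β-yl (2Z)-4-acetoxy-2-methylbut-2-enoate | C=C[C@]1(C)C[C@@H](OC(=O)/C(C)=C\COC(C)=O)[C@H]2C(=C)CO[C@H]2[C@H]1C(=C)CO
F3 | step 18 | 15-(chloroacetoxy)-6β,12-epoxyelema-1,3,11(13)-trien-8β-yl (2Z)-4-acetoxy-2-methylbut-2-enoate | C=C[C@]1(C)C[C@@H](OC(=O)/C(C)=C\COC(C)=O)[C@H]2C(=C)CO[C@H]2[C@H]1C(=C)COC(=O)CCl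
F4 | step 18 | 15-(chloroacetoxy)-6β,12-epoxy-12-hydroxyelema-1,3,11(13)-trien-8β-yl (2Z)-4-acetoxy-2-methylbut-2-enoate | C=C[C@]1(C)C[C@@H](OC(=O)/C(C)=C\COC(C)=O)[C@H]2C(=C)C(O)O[C@H]2[C@H]1C(=C)COC(=O)CCl
F5 | step 3 | racemic (5Z)-6-methylocta-5,7-dien-1-yn-4-ol | C#CCC(O)/C=C(C)\C=C
F6 | step 3 | (4R,5Z)-6-methylocta-5,7-dien-1-yn-4-yl acetate | C#CC[C@@H](OC(C)=O)/C=C(C)\C=C
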